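3 questions stood before the meeting, all on maple, the flask followed so far.

| setting | maple | cedar | flask |
|---|---|---|---|
| starting material | 23 mM | 23 mM | 23 mM |
| first nucleophile | 0.80 equiv | 0.80 equiv | 0.800 equiv |
| second nucleophile | 1.2 equiv | 1.2 equiv | 1.20 equiv |
| protic impurity | 11.5 mM | 7.7 mM | 11.5 mM |
| remark | the very flask that is asked about, followed so far | run made earlier |  |
| time |  |  | 15 d |

- maple (time / d: other capture product / %, target / %): 0.417: 26.6, 45.1; 1.25: 30.9, 54.3; 2.00: 28.8, 54.5; 3.00: 29.6, 53.6; 5.00: 28.4, 53.0; 6.00: 31.5, 54.7
- cedar (time / d: other capture product / %, target / %): 0.625: 29.9, 52.0; 2.08: 32.7, 54.1; 4.00: 32.4, 54.2; 6.00: 31.5, 55.1; 8.00: 31.8, 54.3; 10.0: 29.3, 53.3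

(scatter of a reading: 1 percentage point)

1. share of other capture product in other capture product plus target at 20 min
2. share of other capture product in other capture product plus target at 15 d
3. which of other capture product and target there is more of at 15 d



The analyst reported that both runs level off. She noted that protic impurity stood at 0.500 of the starting material in maple and 0.335 in cedar, and the readings barely moved. The kineticist proposed that the two nucleophiles compete at one shared branch, each taking it in proportion to its amount. He pooled the readings from 1.25 d in maple and 2.08 d in cedar, which gave 0.378. This is the selectivity factor: other capture product over target, divided by second nucleophile over first nucleophile as charged. He froze it. Maple's share then came to 36.2 % at both asked times. Target leads, since the factor times the charge ratio is 0.567, less than one.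

The sceptic objected that 20 min lies before any reading. The earliest maple reading gave a share of 37.1 %, with a scatter of 1 percentage point on each reading.

The forecast was entered: 35.5 % at 20 min, 36 % at 15 d, target ahead. Its ground was that “the products look like kinetically fixed end points”.

Maple gave 37.7 % at 20 min and 36.0 % at 15 d, with target ahead.

    starting material + protic impurity → quenched substrate (k = 0.410 L mol⁻¹ h⁻¹)
    second nucleophile + intermediate → other capture product (k = 21.0 L mol⁻¹ h⁻¹)
    intermediate → solvolysis product (k = 0.140 h⁻¹)
    second nucleophile ⇌ dormant form (K = 0.280, k = 0.0130 h⁻¹)
    starting material → intermediate (k = 0.210 h⁻¹)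
    2 second nucleophile → homo dimer (k = 1.60 L mol⁻¹ h⁻¹)
    first nucleophile + intermediate → target (k = 51.0 L mol⁻¹ h⁻¹)

Up to 1.50 d, with starting material down to 0.0442 %, both nucleophiles captured intermediate and other capture product reached 30.4 %. From then to 15.0 d, second nucleophile fell from 18.9 % to 3.77 % of its charge as homo dimer formed, while target stood at 54.0 %. Maple's factor at 15 d reads 0.375. In a neighbour flask, the same recipe but with 0.320 equiv of first nucleophile, 0.378 gives a share of 58.6 %. That flask gave 62.3 %, with other capture product at 45.9 % and target at 27.8 %.

All runs stem from a simulated flask on assumed constants, noise included.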